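The numbers in the tables were generated by integration on assumed constants; noise was put on by code.

In this closed, stirred vessel the substrate sits in the first phase with the protic impurity, the reagent in the second phase sits in its own layer, and the ratio of volumes stands at 2.0.

| flask | substrate | reagent in the second phase | protic impurity | remark | time | volume of the second phase over the first |
|---|---|---|---|---|---|---|
| Friday's | 1 M | 0.53 M | 0.10 M | run made earlier |  |  |
| flask | 1.0 M | 1.05 M | 0.100 M |  | 12 h | 2.0 |

- Friday's (time / h: product / %, substrate / %): 0.133: 0.1, 96.0; 0.333: 0, 92.5; 0.667: 0.6, 87.6; 1.00: 0, 85.4; 1.33: 0.1, 83.8; 2.00: 0, 82.6; 2.50: 0, 82.1

(readings scatter by 0.3 percentage points)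

- in the second phase: reagent in the second phase; everything else is in the first
- charges count per volume of the first phase; a concentration in a rate is the amount of a species over the volume of its own phase; every rate counts per litre of the first phase
- the earlier runs were read with a standard deviation of 0.3 percentage points
- the earlier runs hold the two phases in the same ratio of volumes as the flask asked about
- what has gone from substrate into another species counts as reacted, even if it can come back

* how much product there is at 12 h, in percent of the substrate charged
* part of the substrate charged that has reacted at 12 h

On Friday the substrate fell quickly, stood at 82.6% by 2.00 h and at 82.1% by 2.50 h, while the product read between 0% and 0.6%. That levelling came earlier than the 12 h asked here, so we expect the quick fall to be over when you come. We read it, as an assumption the readings cannot prove, as a fast pre-equilibrium between the substrate and a hidden form of its own. Friday's last reading then gives 17.9% for what we call the parked share, the part of the substrate not turned into product that sits in the hidden form. Friday's readings make the parked share the large term and the product the small correction, so we reckon reacted as the product plus the parked share of whatever is not product. Please leave the ratio of volumes as it is, because the share was read at that ratio.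

The forecast says 1% product and 35% reacted, taking the hidden species as “most likely a reversible adduct with the reagent”. We differ: with its own product, our rule gives 18.7%, less than its figure.

The flask gives 3.61% product and 20.7% reacted, under this scheme:

    reagent in the reaction phase ⇌ reagent in the second phase, rate k1*([reagent in the reaction phase] - [reagent in the second phase]/K1) per volume of the first phase (partition coefficient = 2.50, kL = 2.28 × 10⁻⁵ /s)
    substrate + reagent in the reaction phase → product (k = 2.46 × 10⁻⁵ /M/s)
    substrate ⇌ dormant form (K = 0.215, k = 8.67 × 10⁻⁵ /s)
    reagent in the reaction phase + protic impurity → quenched reagent (k = 4.30 × 10⁻⁴ /M/s)

Raising the reagent in the second phase of Friday's run from 0.53 M to 1.05 M, with the time held at that run's last reading, gives 17.8% reacted against 17.6%. With the product found, the parked share gives 20.9% reacted for this flask. For the same flask read at 30 h, with 12.0% product, it gives 27.8%, and that flask stands at 27.6%.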